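**Retrosynthetic overview** (numbers follow the forward route; primed locants are the side-chain atoms of the target, C1' = ArO–CH2)
1. 9 ⇒ C1'–O(aryl) bond: isofraxidin 6 plus the C11 dihydroxy carboxylate 7, whose carboxyl carbon leaves as CO2 in a light-driven Cu(II) decarboxylative C(sp3)–O coupling (key step).
2. 7 ⇒ hydroxy lactone 5 ⇒ C3'–C4' bond: chelate-controlled addition of homoprenylMgBr to α-hydroxy ketone 3, so C3' is set by C2'.
3. 3 ⇒ C3'–CH3 bond: mono-addition of MeLi to D-malic acid acetonide 1, in which C2' is bought.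
4. Rings: the coumarin bicycle is bought intact in 6; the only ring made is the temporary γ-lactone of 5 (step 2), opened again in step 3.

Assumption: (R)-2,2-dimethyl-5-oxo-1,3-dioxolane-4-acetic acid (D-malic acid acetonide), isofraxidin and 5-bromo-2-methylpent-2-ene are taken as purchasable; homoprenyl = 4-methylpent-3-en-1-yl.

**Step 1**
Reactants: 1 (R)-2-(2,2-dimethyl-5-oxo-1,3-dioxolan-4-yl)acetic acid
Product: 3 (3R)-3-hydroxy-4-oxopentanoic acid, via dilithium hemiketal alkoxide 2 (not isolated)
Conditions: MeLi (2.05 equiv), THF, −78 °C, 1 h; 1 M HCl, −78 → 0 °C; NaCl, EtOAc extraction, crude used directly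
Reagents that add atoms: methyllithium, C[Li]
Why: Organolithium mono-addition to an activated lactone: the first equivalent of MeLi only deprotonates CO2H, the second adds to the dioxolanone C=O, and the tetrahedral lithium hemiketal alkoxide 2 does not collapse at −78 °C, so the methyl ketone is released only on acidic quench (with loss of acetone) and cannot over-add; the bought stereocentre (future C2') is not touched.

**Step 2**
Reactants: 3 (3R)-3-hydroxy-4-oxopentanoic acid
Product: 5 (4R,5R)-4-hydroxy-5-methyl-5-(4-methylpent-3-en-1-yl)oxolan-2-one, via dihydroxy acid 4 (not isolated)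
Conditions: homoprenylMgBr (3.3 equiv; from 5-bromo-2-methylpent-2-ene, Mg, THF), THF, −78 → −30 °C; 1 M HCl, 0 °C; PPTS (cat.), CH2Cl2, rt
Reagents that add atoms: 4-methylpent-3-en-1-ylmagnesium bromide, CC(C)=CCC[Mg]Br
Why: Cram chelate-controlled Grignard addition: after double deprotonation the magnesium α-alkoxide and the ketone oxygen form a five-membered chelate, the nucleophile enters from the face of C2'–H (anti to the CH2CO2– arm), which sets C3' as R (2',3'-syn diol, the relationship in the target), and the γ-hydroxy acid 4 lactonizes on acidification.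

**Step 3**
Reactants: 5 (4R,5R)-4-hydroxy-5-methyl-5-(4-methylpent-3-en-1-yl)oxolan-2-one; 6 isofraxidin (7-hydroxy-6,8-dimethoxy-2H-chromen-2-one)
Product: 9 target, via cesium dihydroxynonenoate 7 (not isolated), via cesium isofraxidin-7-olate 8 (not isolated)
Conditions: (i) 5, CsOH·H2O (1.0 equiv), THF/H2O, rt; (ii) 6, CsOH·H2O (1.0 equiv); evaporate, PhMe azeotrope; (iii) Cu(OTf)2 (2.2 equiv), 4 Å MS, MeCN (0.05 M), 427 nm LEDs, N2, 25 °C
Reagents that add atoms: none
Why: Proposed new method: Cu(II)-LMCT decarboxylative C(sp3)–O(aryl) coupling of a free, unprotected hydroxy carboxylate — 427 nm excitation of the Cu(II) carboxylate of 7 (O→Cu charge transfer) gives the carboxyl radical, which loses CO2 to the primary C1' radical; this is captured by a second Cu(II) aryloxide (from 8) to an alkyl–Cu(III)–OAr species that reductively eliminates the C1'–O bond (net 2 Cu(II) → 2 Cu(I)), while C2' and C3' are not radical centres and keep their configuration; the closest known reaction types are the Cu/photoredox decarboxylative etherification of N-hydroxyphthalimide esters with phenols and the Cu(II)-LMCT decarboxylative coupling of carboxylic acids with nucleophiles, neither shown for an unactivated primary acid with free β,γ-hydroxyls, which cannot be made into a redox-active ester without lactonizing.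

**Compound list**
1 | (R)-2-(2,2-dimethyl-5-oxo-1,3-dioxolan-4-yl)acetic acid (D-malic acid acetonide) | OC(=O)C[C@H]1OC(C)(C)OC1=O | starting material
2 | dilithium salt (alkoxide and carboxylate) of 2-[(4R)-5-hydroxy-2,2,5-trimethyl-1,3-dioxolan-4-yl]acetic acid, hemiketal carbon unassigned | [Li+].[Li+].[O-]C(=O)C[C@H]1OC(C)(C)OC1(C)[O-] | intermediate (not isolated)
3 | (3R)-3-hydroxy-4-oxopentanoic acid | OC(=O)C[C@@H](O)C(C)=O | intermediate
4 | (3R,4R)-3,4-dihydroxy-4,8-dimethylnon-7-enoic acid | OC(=O)C[C@@H](O)[C@](C)(O)CCC=C(C)C | intermediate (not isolated)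
5 | (4R,5R)-4-hydroxy-5-methyl-5-(4-methylpent-3-en-1-yl)oxolan-2-one | O=C1C[C@@H](O)[C@@](C)(CCC=C(C)C)O1 | intermediate
6 | isofraxidin, 7-hydroxy-6,8-dimethoxy-2H-chromen-2-one | COc1cc2ccc(=O)oc2c(OC)c1O | starting material
7 | cesium (3R,4R)-3,4-dihydroxy-4,8-dimethylnon-7-enoate | [Cs+].[O-]C(=O)C[C@@H](O)[C@](C)(O)CCC=C(C)C | intermediate (not isolated)
8 | cesium 6,8-dimethoxy-2-oxo-2H-chromen-7-olate | [Cs+].COc1cc2ccc(=O)oc2c(OC)c1[O-] | intermediate (not isolated)
9 | 7-{[(2R,3R)-2,3-dihydroxy-3,7-dimethyloct-6-en-1-yl]oxy}-6,8-dimethoxy-2H-chromen-2-one | COc1cc2ccc(=O)oc2c(OC)c1OC[C@@H](O)[C@](C)(O)CCC=C(C)C | target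

**Step count and risks**
Total steps: 3. Longest linear sequence: 3 steps (1 → 3 → 5 → 9); 6 enters in the last step.

Most likely to fail, in this order:

Step 3 (the proposed new coupling). The C1' radical can cyclize 6-exo onto the C6'=C7' alkene, the alkyl–Cu(III) species can undergo β-hydride loss instead of C–O elimination, and Cu(II) can oxidize the electron-rich aryloxide or cleave the glycol. Fallback with known chemistry, setting out from isofraxidin 6 and coming back at 9: 6 opens purchased methyl (R)-glycidate at C3 (cat. CsF, DMF, 60 °C) to methyl (2R)-3-[(6,8-dimethoxy-2-oxo-2H-chromen-7-yl)oxy]-2-hydroxypropanoate F1. Me(MeO)NH·HCl/iPrMgCl (THF, −20 °C) converts this into the Weinreb amide (2R)-3-[(6,8-dimethoxy-2-oxo-2H-chromen-7-yl)oxy]-2-hydroxy-N-methoxy-N-methylpropanamide F2. MeMgBr (2.2 equiv, −40 °C) gives the ketone 7-{[(2R)-2-hydroxy-3-oxobutyl]oxy}-6,8-dimethoxy-2H-chromen-2-one F3. Chelate-controlled addition of homoprenylMgBr (2.2 equiv, THF, −78 °C, inverse addition) then gives 9. The ether bond is made here by thermal epoxide opening; the price is that the coumarin lactone must survive three organomagnesium steps, which is why this is not the main route.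

Step 1 (MeLi mono-addition). Over-addition, enolization of the dioxolanone (loss of ee) or poor recovery of the very polar keto acid are possible. Fallback, setting out from 1 and coming back at 3: 1 is opened with Me(MeO)NH·HCl/iPrMgCl (4 equiv, THF, −20 °C) to the Weinreb amide (R)-3-hydroxy-4-[methoxy(methyl)amino]-4-oxobutanoic acid F4, whose stable N-methoxy chelate guarantees a single addition of MeMgBr (3.2 equiv, 0 °C) to give 3.

Step 2 (Grignard addition to the unprotected keto acid). The magnesium dianion may be insoluble, may enolize, or may give lower dr through a competing carboxylate chelate. Fallback, setting out from 3 and coming back at 5: 3 is esterified (TMSCHN2, MeOH/PhMe) to methyl (3R)-3-hydroxy-4-oxopentanoate F5 and protected (PMB trichloroacetimidate, cat. CSA) as methyl (3R)-3-[(4-methoxyphenyl)methoxy]-4-oxopentanoate F6. Pre-complexation with MgBr2·OEt2 in CH2Cl2 and addition of homoprenylMgBr at −78 °C (ether-oxygen Cram chelate) gives, after lactonization of the tertiary alkoxide onto the ester, (4R,5R)-4-[(4-methoxyphenyl)methoxy]-5-methyl-5-(4-methylpent-3-en-1-yl)oxolan-2-one F7. DDQ (CH2Cl2/H2O) then frees 5.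

**Further compounds**
F1 | step 3 | methyl (2R)-3-[(6,8-dimethoxy-2-oxo-2H-chromen-7-yl)oxy]-2-hydroxypropanoate | COc1cc2ccc(=O)oc2c(OC)c1OC[C@@H](O)C(=O)OC
F2 | step 3 | (2R)-3-[(6,8-dimethoxy-2-oxo-2H-chromen-7-yl)oxy]-2-hydroxy-N-methoxy-N-methylpropanamide | COc1cc2ccc(=O)oc2c(OC)c1OC[C@@H](O)C(=O)N(C)OC
F3 | step 3 | 7-{[(2R)-2-hydroxy-3-oxobutyl]oxy}-6,8-dimethoxy-2H-chromen-2-one | COc1cc2ccc(=O)oc2c(OC)c1OC[C@@H](O)C(C)=O
F4 | step 1 | (R)-3-hydroxy-4-[methoxy(methyl)amino]-4-oxobutanoic acid | OC(=O)C[C@@H](O)C(=O)N(C)OC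
F5 | step 2 | methyl (3R)-3-hydroxy-4-oxopentanoate | COC(=O)C[C@@H](O)C(C)=O
F6 | step 2 | methyl (3R)-3-[(4-methoxyphenyl)methoxy]-4-oxopentanoate | COC(=O)C[C@@H](OCc1ccc(OC)cc1)C(C)=O
F7 | step 2 | (4R,5R)-4-[(4-methoxyphenyl)methoxy]-5-methyl-5-(4-methylpent-3-en-1-yl)oxolan-2-one | O=C1C[C@@H](OCc2ccc(OC)cc2)[C@@](C)(CCC=C(C)C)O1
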